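## Structural features

16 is a diaryl ether: two benzene rings, ring A and ring B, joined only by one oxygen between C1 of ring A and C1' of ring B. Ring A is pentasubstituted (C1 O-aryl, C2 Br, C3 Br, C4 H, C5 Br, C6 OMe) and ring B is tetrasubstituted (C1' O-aryl, C2' H, C3' Br, C4' H, C5' Br, C6' OH). There is no stereocentre, so no stereocentres stand next to each other, and with a hydrogen at C2' the ether axis is not expected to be configurationally stable. The fragile points are the five aryl C–Br bonds (towards low-valent metals, organolithiums and hydrogenolysis), the ring A C4–H between two bromines (acidic enough for metalation and halogen migration), and the C6' oxygen, which must end as a free phenol while the C6 methyl ether stays. The real difficulty is twofold. The ether oxygen lies between a doubly ortho-substituted ring A carbon and an ortho-oxygenated ring B carbon, a poor case for copper- or palladium-mediated C–O coupling on a pentabromide. In addition, the bromine pattern is not the one that bromination of an assembled diaryl ether gives, since ring A keeps hydrogen at C4, para to the ether oxygen. The key step uses the fact that the run C2'(H)–C3'(Br)–C4'(H)–C5'(Br) of ring B is C6–C5–C4–C3 of 12 (3,5-dibromo-2H-pyran-2-one), while C1'(O-aryl)–C6'(OH) is a two-carbon unit at the oxidation level of an aryloxyacetic acid.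

## Logic of the disconnections

16 to 15: the O–Si bond at C6' is cut. The ring-forming step delivers this oxygen silylated, and a silyl group is the one mask that can be removed without touching the C6 methyl ether. Nothing is gained in skeleton. The forward step needs a fluoride source mild enough to leave five C–Br bonds and the methyl ether alone.

15 to 10 and 12: the ring B bonds C1'–C2' and C5'–C6' are cut. The four carbons C2' to C5', with both bromines already in place, are C6 to C3 of 12. The other two carbons come from 10 with both oxygens and with the ether bond to ring A already made. Ring B disappears, and the hindered diaryl ether problem becomes an ordinary alkyl aryl ether made earlier by alkylation. The forward step must join the CH carbon of 10 to C6 of 12, lose CO2, and aromatise by loss of silanol and not of aryloxide.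

12 to 11: the C3–Br and C5–Br bonds are cut, the latter traced back to the C5 carboxyl group. 11 is a cheap ring that carries a leaving carbon where one bromine is needed. The forward step must combine ipso-bromodecarboxylation with C3 bromination without opening the lactone.

10 to 8: both O–Si bonds are cut and the C=C bond returns to the CH2–C(=O) unit of a stable carboxylic acid. The forward step is a double silylation through an ester enolate. It must not metalate the ring A C4–H or attack a C–Br bond, which decides the choice of base.

8 to 5 and 6: the O–CH2 bond is cut. This reduces the two-carbon unit to a commercial halo ester and leaves ring A as a phenol. The forward step is the alkylation of a hindered, acidic phenoxide, with ester cleavage in the same flask.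

5 to 3 (through 4): the ring A C1–O bond is traced back to a C1–CHO bond. A formyl group is an oxygen surrogate that cannot be confused with the other oxygen, so no catechol ever has to be differentiated. The forward step needs aryl, not hydride, migration in a peracid oxidation.

3 to 2: the O–CH3 bond is cut. Methylation is placed while the second oxygen is still a carbon substituent. The forward step is a routine alkylation.

2 to 1: the C3–Br and C5–Br bonds of ring A are cut. In 1 the one bromine that no oxygen can direct (C2, meta to the future methoxy group) is already present. The free hydroxyl at C6 directs the other two to its ortho and para positions, and C4 stays free because it is meta to the hydroxyl. This entry is preferred to formylating a tribrominated phenol at its single, hindered ortho position. The forward step must stop at the dibromide and avoid ipso attack at the formyl group.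

## Other disconnections considered

Alternative 1: The cut removes C5' from ring B by breaking C5'–C6' and C5'–C4'. This leaves a five-membered carbocycle, the silyl dienol ether A1, 2-(tert-butyldimethylsilyloxy)-3-(2,3,5-tribromo-6-methoxyphenoxy)cyclopenta-1,3-diene. A1 would come from the enone A3, 2-(2,3,5-tribromo-6-methoxyphenoxy)cyclopent-2-en-1-one, and ultimately from 5.
- Forward key step: dibromocarbene, generated from a haloform and an alkoxide base, would add to the silyl enol ether double bond of A1. The dibromocyclopropane would open with loss of bromide and of the silyl group, and the resulting bromodienone would tautomerise to A2, 2-bromo-6-(2,3,5-tribromo-6-methoxyphenoxy)phenol. A bromination para to the hydroxyl (C3') would then finish 16.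
- In its favour: the inserted carbon brings the C5' bromine to its place by construction. The phenol is released without a separate deprotection, a point on which it is better than the chosen plan. The reagents are cheap, and ring B is built on an ether bond that already exists, which is equal to the chosen plan.
- Against it here: A1 is a cyclopentadiene, prone to 1,5-hydrogen shifts that move the CH2 group and to dimerisation. The carbene must choose the silyl enol ether over the aryl enol ether double bond. The alkoxide and the trihalomethyl anion are the kind of reagents that endanger the ring A C4–H between two bromines. The phenoxide of A2 formed in the flask is itself a carbene acceptor in the Reimer–Tiemann sense.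
- Comparison: in structure it delivers ring B with one of its two bromines, where the chosen cycloaddition delivers both. In mechanism it replaces one orientation question by a chemoselectivity question under strongly basic conditions, which the chosen step avoids altogether. In step count it is about level (5, A3, A1, A2, final bromination), so length does not decide.

Alternative 2: Here ring A is built. The cuts at C1–C2 and C5–C6 give the symmetrical diene A4, 2,5-dibromothiophene 1,1-dioxide, and A5, the ketene bis(tert-butyldimethylsilyl) acetal of [2-(benzyloxy)-3,5-dibromophenoxy]acetic acid. A5 would be made from the phenol A7, 2-(benzyloxy)-3,5-dibromophenol.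
- Forward key step: a [4+2] cycloaddition, cheletropic extrusion of the sulfonyl bridge and loss of silanol would give A6, the tert-butyldimethylsilyl ether of 2-[2-(benzyloxy)-3,5-dibromophenoxy]-3,6-dibromophenol.
- In its favour: the diene is symmetrical, so the orientation problem of the chosen step does not exist, and on this point it is better. The sulfonyl bridge should leave at least as easily as the lactone bridge of 13 (equal or better). The silanol-only aromatisation follows the same logic (equal).
- Against it here: A6 has two of the three ring A bromines and a silyl ether where the methyl ether belongs. Desilylation, bromination at C3 para to the phenol (which leads to A9), O-methylation and debenzylation must follow. The debenzylation needs a Lewis acid that spares the new methyl ether, because hydrogenolysis would attack C–Br bonds. A4 must be made by exhaustive oxidation of the thiophene and belongs to a class that dimerises with loss of the sulfonyl bridge.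
- Comparison: in structure it builds the ring that needs the most adjustment afterwards, while the chosen plan builds a ring that is complete on arrival. In mechanism the two are the same kind of cycloaddition and extrusion sequence. In step count it is longer by about four steps and one protecting group.

Alternative 3: No ring bond is cut. Ring A is traced back to A10, cyclohexane-1,3-dione, by removing the aromatic unsaturation and two C–Br bonds, which gives the enone A8, 2-[2-(benzyloxy)-3,5-dibromophenoxy]-3-bromocyclohex-2-en-1-one.
- Forward key step: three equivalents of elemental bromine would brominate A8 next to the carbonyl and eliminate to the phenol tautomer. They would then brominate ortho and para to the new hydroxyl, giving A9, 2-[2-(benzyloxy)-3,5-dibromophenoxy]-3,4,6-tribromophenol.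
- Remark on locants: in the ring A numbering of 16 the two bonds formed are C3–Br and C5–Br (C4 and C6 of the enone). C2–Br is already present in A8 as the vinylic bromide.
- In its favour: the ring A carbons are bought as a ring, and aromatisation and two brominations share one flask. The positions follow from the carbonyl position and the ortho/para direction of a phenol, which is more predictable than the orientation of a cycloaddition, so on this point it is better.
- Against it here: A8 needs a C–O bond at C2 of a 1,3-dione (diazo transfer, Rh2(OAc)4-catalysed O–H insertion with A7, then vinyl bromide formation). The key step liberates four equivalents of strong acid beside a benzyl ether. It also exposes ring B (C4', para to the ether oxygen) and the benzylic position to bromine. Methylation and Lewis-acid debenzylation in the presence of a methyl ether still follow.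
- Comparison: in structure it closes no ring and needs a protecting group on ring B, where the chosen plan needs none beyond the silyl group that the key step itself installs. In mechanism it is ionic and simple but less chemoselective on a substrate with two arenes. In step count it is about level with the chosen plan (equal).

Key step: step 7

Remark on the chemistry: 16 has no stereocentre, so no descriptor is needed; 13 and 14 are racemic mixtures whose stereocentres disappear on aromatisation. Compounds 1, 6 and 11 are taken as catalogue compounds. The ring A phenol 5 is the isomer with hydrogen para to the hydroxyl, as the target requires, not the isomer that direct bromination of guaiacol would give.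

## Steps

Step 1
Reactants: 1 2-bromo-6-hydroxybenzaldehyde
Product: 2 2,3,5-tribromo-6-hydroxybenzaldehyde
Conditions: Br2 (2.1 equiv), NaOAc, AcOH, rt
Reagents that add atoms: bromine, BrBr
Why: Electrophilic aromatic bromination: the hydroxyl at C6 directs to its free ortho (C5) and para (C3) positions, both meta to the formyl group, while C4 is meta to the hydroxyl and stays free, so the ring A bromine pattern is set without a selectivity question; the acetate buffer is meant to suppress ipso-bromodeformylation.

Step 2
Reactants: 2 2,3,5-tribromo-6-hydroxybenzaldehyde
Product: 3 2,3,5-tribromo-6-methoxybenzaldehyde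
Conditions: MeI, K2CO3, DMF, rt to 40 °C
Reagents that add atoms: iodomethane, CI
Why: Williamson O-methylation of an acidic phenol; methylating before the second oxygen exists means that two phenols never have to be told apart.

Step 3
Reactants: 3 2,3,5-tribromo-6-methoxybenzaldehyde
Product: 5 2,3,5-tribromo-6-methoxyphenol, via aryl formate 4 (not isolated)
Conditions: mCPBA, CH2Cl2, 40 °C; then MeOH, HCl (cat.), rt
Reagents that add atoms: 3-chloroperoxybenzoic acid, OOC(=O)c1cccc(Cl)c1
Why: Baeyer–Villiger oxidation of an ortho-alkoxybenzaldehyde: the ortho methoxy group should favour aryl over hydride migration in the Criegee intermediate, and the aryl formate 4 is cleaved by acid-catalysed methanolysis, which leaves the methyl ether and the C–Br bonds alone.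

Step 4
Reactants: 5 2,3,5-tribromo-6-methoxyphenol; 6 methyl bromoacetate
Product: 8 (2,3,5-tribromo-6-methoxyphenoxy)acetic acid, via methyl ester 7 (not isolated)
Conditions: K2CO3, DMF, 50 °C; then LiOH, H2O, rt; HCl work-up
Reagents that add atoms: lithium hydroxide, [Li+].[OH-]
Why: Williamson alkylation of the phenoxide of 5 with an α-halo ester (SN2 at an activated primary carbon tolerates the two ortho substituents), then saponification of the unhindered methyl ester in the same flask; the aryl methyl ether is inert to hydroxide at room temperature.

Step 5
Reactants: 8 (2,3,5-tribromo-6-methoxyphenoxy)acetic acid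
Product: 10 ketene bis(tert-butyldimethylsilyl) acetal of (2,3,5-tribromo-6-methoxyphenoxy)acetic acid, via silyl ester 9 (not isolated)
Conditions: TBSCl (2.4 equiv), LiN(SiMe3)2 (1.05 equiv), THF, 0 °C to rt; then DMPU, LiN(SiMe3)2 (1.2 equiv), −78 to 0 °C; pentane, filtration
Reagents that add atoms: tert-butyldimethylsilyl chloride, CC(C)(C)[Si](C)(C)Cl
Why: Silylation of the lithium carboxylate gives 9, whose α-CH2 (activated by the ester and the aryloxy group) is deprotonated by the disilazide in the presence of the silyl chloride and trapped on oxygen, the enolisation used for glycolate Ireland–Claisen substrates. The weak amide base and the internal quench are chosen so that the ring A C4–H between two bromines is not metalated. With two identical silyl groups 10 has no alkene isomers, and either silanol loss in step 7 leads to the same product.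

Step 6
Reactants: 11 coumalic acid (2-oxo-2H-pyran-5-carboxylic acid)
Product: 12 3,5-dibromo-2H-pyran-2-one
Conditions: NBS (2.5 equiv), LiOAc (cat.), MeCN–H2O, rt
Reagents that add atoms: N-bromosuccinimide, O=C1CCC(=O)N1Br
Why: Hunsdiecker-type bromodecarboxylation of the C5 carboxylate (ipso attack on the enol-ether-like C5=C6 bond, then loss of CO2) combined with electrophilic bromination at C3; this is a known type of access to brominated 2-pyrones.

Step 7
Reactants: 10 ketene bis(tert-butyldimethylsilyl) acetal of (2,3,5-tribromo-6-methoxyphenoxy)acetic acid; 12 3,5-dibromo-2H-pyran-2-one
Product: 15 tert-butyl[2,4-dibromo-6-(2,3,5-tribromo-6-methoxyphenoxy)phenoxy]dimethylsilane, via bridged lactone 13 (not isolated), via cyclohexadiene 14 (not isolated)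
Conditions: 10 (1.5 equiv), PhMe, 100 °C, sealed tube, Ar; then PPTS (cat.), rt
Reagents that add atoms: none
Why: The electron-rich alkene of 10 (largest HOMO coefficient on the CH(O-aryl) carbon) should add to the low-lying LUMO of 12 in an asynchronous inverse-electron-demand [4+2] cycloaddition, the CH carbon bonding to pyrone C6 and the acetal carbon closing onto C3 to give bridged lactone 13. 13 should lose CO2 by a retro-[4+2] reaction to diene 14, in which C6' carries two silyloxy groups and no hydrogen, so the only aromatising 1,2-elimination removes C1'–H and one silyloxy group as silanol (acid-assisted through an O-silyl arenium ion) and the aryloxy group is kept. The closest known reaction type is the Diels–Alder, decarboxylation and elimination benzannulation of 2-pyrones with ketene acetals, together with the cycloadditions of 3,5-dibromo-2-pyrone with enol ethers. Ring B closes in the [4+2] mode, a six-membered carbocycle from the four carbons C3 to C6 of 12 and the two alkene carbons of 10, with C1'–C2' and C5'–C6' formed in one operation. No stereocentre survives: those of 13 and 14 vanish on aromatisation, so endo or exo approach is irrelevant. The step needs regioselectivity, and matched polarisation should secure it: C6 of 12 is the δ-terminus of the dienoate and gives a bromine-stabilised dienolate on attack, while in 10 two silyloxy donors on one carbon outweigh a single aryloxy donor whose aryl group is electron-poor. It also needs chemoselectivity towards five C–Br bonds and the acidic ring A C4–H, which follows from the absence of any metal or strong base. Because both acetal oxygens carry the same silyl group either elimination gives 15, and any 16 formed by adventitious desilylation is simply carried into step 8.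

Step 8
Reactants: 15 tert-butyl[2,4-dibromo-6-(2,3,5-tribromo-6-methoxyphenoxy)phenoxy]dimethylsilane
Product: 16 2,4-dibromo-6-(2,3,5-tribromo-6-methoxyphenoxy)phenol
Conditions: KHF2, MeOH, rt
Reagents that add atoms: none
Why: Fluoride-induced cleavage of an aryl silyl ether: the Si–O bond of an electron-poor phenol should be cleaved by bifluoride at room temperature, conditions under which the aryl methyl ether, the diaryl ether and the C–Br bonds are inert.

## Compound list

1 | 2-bromo-6-hydroxybenzaldehyde | O=Cc1c(O)cccc1Br | starting material
2 | 2,3,5-tribromo-6-hydroxybenzaldehyde | O=Cc1c(O)c(Br)cc(Br)c1Br | intermediate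
3 | 2,3,5-tribromo-6-methoxybenzaldehyde | COc1c(Br)cc(Br)c(Br)c1C=O | intermediate
4 | 2,3,5-tribromo-6-methoxyphenyl formate | COc1c(Br)cc(Br)c(Br)c1OC=O | intermediate
5 | 2,3,5-tribromo-6-methoxyphenol | COc1c(Br)cc(Br)c(Br)c1O | intermediate
6 | methyl bromoacetate | COC(=O)CBr | starting material
7 | methyl (2,3,5-tribromo-6-methoxyphenoxy)acetate | COC(=O)COc1c(OC)c(Br)cc(Br)c1Br | intermediate
8 | (2,3,5-tribromo-6-methoxyphenoxy)acetic acid | COc1c(Br)cc(Br)c(Br)c1OCC(=O)O | intermediate
9 | tert-butyldimethylsilyl (2,3,5-tribromo-6-methoxyphenoxy)acetate | COc1c(Br)cc(Br)c(Br)c1OCC(=O)O[Si](C)(C)C(C)(C)C | intermediate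
10 | ketene bis(tert-butyldimethylsilyl) acetal of (2,3,5-tribromo-6-methoxyphenoxy)acetic acid, 1,1-bis(tert-butyldimethylsilyloxy)-2-(2,3,5-tribromo-6-methoxyphenoxy)ethene | COc1c(Br)cc(Br)c(Br)c1OC=C(O[Si](C)(C)C(C)(C)C)O[Si](C)(C)C(C)(C)C | intermediate
11 | coumalic acid (2-oxo-2H-pyran-5-carboxylic acid) | O=C(O)C1=COC(=O)C=C1 | starting material
12 | 3,5-dibromo-2H-pyran-2-one | O=C1OC=C(Br)C=C1Br | intermediate
13 | 4,7-dibromo-5,5-bis(tert-butyldimethylsilyloxy)-6-(2,3,5-tribromo-6-methoxyphenoxy)-2-oxabicyclo[2.2.2]oct-7-en-3-one (racemic, mixture of C6 epimers) | O=C1OC2C(Br)=CC1(Br)C(O[Si](C)(C)C(C)(C)C)(O[Si](C)(C)C(C)(C)C)C2Oc1c(OC)c(Br)cc(Br)c1Br | intermediate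
14 | 1,3-dibromo-6,6-bis(tert-butyldimethylsilyloxy)-5-(2,3,5-tribromo-6-methoxyphenoxy)cyclohexa-1,3-diene (racemic) | BrC1=CC(Br)=CC(Oc2c(OC)c(Br)cc(Br)c2Br)C1(O[Si](C)(C)C(C)(C)C)O[Si](C)(C)C(C)(C)C | intermediate
15 | tert-butyl[2,4-dibromo-6-(2,3,5-tribromo-6-methoxyphenoxy)phenoxy]dimethylsilane | COc1c(Br)cc(Br)c(Br)c1Oc1cc(Br)cc(Br)c1O[Si](C)(C)C(C)(C)C | intermediate
16 | 2,4-dibromo-6-(2,3,5-tribromo-6-methoxyphenoxy)phenol | COc1c(Br)cc(Br)c(Br)c1Oc1cc(Br)cc(Br)c1O | target

## Step count and least certain steps

Total step count: 8. Longest linear sequence: 7 steps (steps 1 to 5, then 7 and 8); step 6 is a one-step side branch that joins at step 7.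

Step 7 (key step). Four processes are most likely to go wrong:
- interception of the zwitterion after the first C–C bond by silyl transfer, so that conjugate addition occurs without ring closure;
- leakage into the reversed orientation of addition;
- hydrolysis of 10 by traces of water before it meets 12;
- decarboxylation so slow that 10 decomposes at the temperature required.

The fallback gives up the de novo construction of ring B and forms the ether by nucleophilic aromatic substitution. It sets out from 5 and comes back at 16. The phenoxide of 5 (K2CO3, DMF, 60 °C) displaces fluoride from 1,5-dibromo-3-fluoro-2-nitrobenzene F1, activated by the ortho nitro group. This gives 1,5-dibromo-2-nitro-3-(2,3,5-tribromo-6-methoxyphenoxy)benzene F2. Reduction with Fe powder and NH4Cl in EtOH–H2O, which spares C–Br bonds, gives 2,4-dibromo-6-(2,3,5-tribromo-6-methoxyphenoxy)aniline F3. Diazotisation with NaNO2 in H2SO4 gives 2,4-dibromo-6-(2,3,5-tribromo-6-methoxyphenoxy)benzenediazonium hydrogensulfate F4, and hydroxydediazoniation with Cu2O and Cu(NO3)2 in water gives 16.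

Step 5. The likely failures are competing metalation of the ring A C4–H with halogen migration, C-silylation in place of O-silylation, fragmentation of the ester enolate to a ketene, and hydrolysis of 10 during isolation. The fallback replaces amide-base deprotonation by soft enolisation. It sets out from 8 and comes back at 10, passing through 9: TBSOTf (2.3 equiv) and Et3N (3 equiv) in Et2O at 0 °C to rt silylate the acid and then activate the silyl ester carbonyl, so that the amine suffices to remove the α-hydrogen. No organometallic base is present and no new compound arises.

Step 3. The likely failures are hydride migration in place of aryl migration in the Criegee intermediate, which means oxidation to the benzoic acid, and slow peracid addition to a carbonyl flanked by two ortho substituents. The fallback removes the migrating hydrogen. It sets out from 3 and comes back at 5. MeMgBr in THF at −78 °C gives racemic 1-(2,3,5-tribromo-6-methoxyphenyl)ethan-1-ol F5. Dess–Martin periodinane gives 1-(2,3,5-tribromo-6-methoxyphenyl)ethan-1-one F6. Baeyer–Villiger oxidation with CF3CO3H (from urea–H2O2 and trifluoroacetic anhydride, Na2HPO4, CH2Cl2), in which aryl reliably outruns methyl, gives 2,3,5-tribromo-6-methoxyphenyl acetate F7. Acid-catalysed methanolysis of F7 gives 5.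

## Further compounds

F1 | step 7 | 1,5-dibromo-3-fluoro-2-nitrobenzene | O=[N+]([O-])c1c(F)cc(Br)cc1Br
F2 | step 7 | 1,5-dibromo-2-nitro-3-(2,3,5-tribromo-6-methoxyphenoxy)benzene | COc1c(Br)cc(Br)c(Br)c1Oc1cc(Br)cc(Br)c1[N+](=O)[O-]
F3 | step 7 | 2,4-dibromo-6-(2,3,5-tribromo-6-methoxyphenoxy)aniline | COc1c(Br)cc(Br)c(Br)c1Oc1cc(Br)cc(Br)c1N
F4 | step 7 | 2,4-dibromo-6-(2,3,5-tribromo-6-methoxyphenoxy)benzenediazonium hydrogensulfate | COc1c(Br)cc(Br)c(Br)c1Oc1cc(Br)cc(Br)c1[N+]#N.OS(=O)(=O)[O-]
F0 | step 5 | none | none
F5 | step 3 | 1-(2,3,5-tribromo-6-methoxyphenyl)ethan-1-ol (racemic) | COc1c(Br)cc(Br)c(Br)c1C(C)O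
F6 | step 3 | 1-(2,3,5-tribromo-6-methoxyphenyl)ethan-1-one | COc1c(Br)cc(Br)c(Br)c1C(C)=O
F7 | step 3 | 2,3,5-tribromo-6-methoxyphenyl acetate | COc1c(Br)cc(Br)c(Br)c1OC(C)=O
A1 | alternative 1 | 2-(tert-butyldimethylsilyloxy)-3-(2,3,5-tribromo-6-methoxyphenoxy)cyclopenta-1,3-diene | CC(C)(C)[Si](C)(C)OC1=CCC=C1Oc1c(OC)c(Br)cc(Br)c1Br
A2 | alternative 1 | 2-bromo-6-(2,3,5-tribromo-6-methoxyphenoxy)phenol | COc1c(Br)cc(Br)c(Br)c1Oc1cccc(Br)c1O
A3 | alternative 1 | 2-(2,3,5-tribromo-6-methoxyphenoxy)cyclopent-2-en-1-one | COc1c(Br)cc(Br)c(Br)c1OC1=CCCC1=O
A4 | alternative 2 | 2,5-dibromothiophene 1,1-dioxide | O=S1(=O)C(Br)=CC=C1Br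
A5 | alternative 2 | ketene bis(tert-butyldimethylsilyl) acetal of [2-(benzyloxy)-3,5-dibromophenoxy]acetic acid | CC(C)(C)[Si](C)(C)OC(=COc1cc(Br)cc(Br)c1OCc1ccccc1)O[Si](C)(C)C(C)(C)C
A6 | alternative 2 | tert-butyldimethylsilyl ether of 2-[2-(benzyloxy)-3,5-dibromophenoxy]-3,6-dibromophenol | CC(C)(C)[Si](C)(C)Oc1c(Br)ccc(Br)c1Oc1cc(Br)cc(Br)c1OCc1ccccc1
A7 | alternative 2 | 2-(benzyloxy)-3,5-dibromophenol | Oc1cc(Br)cc(Br)c1OCc1ccccc1
A8 | alternative 3 | 2-[2-(benzyloxy)-3,5-dibromophenoxy]-3-bromocyclohex-2-en-1-one | O=C1CCCC(Br)=C1Oc1cc(Br)cc(Br)c1OCc1ccccc1
A9 | alternative 3 | 2-[2-(benzyloxy)-3,5-dibromophenoxy]-3,4,6-tribromophenol | Oc1c(Br)cc(Br)c(Br)c1Oc1cc(Br)cc(Br)c1OCc1ccccc1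
A10 | alternative 3 | cyclohexane-1,3-dione | O=C1CCCC(=O)C1
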